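Ring B of this ent-labdane (labdane numbering) is a 3-methylcyclohex-2-enone (C6=O, C7=C8) next to the C9/C10 stereodiad, which is the retron of a Danishefsky-type diene added across an E-trisubstituted alkene. The route builds an open-chain (2E)-trienal from methyl geranate and closes rings A and B in one catalytic enantioselective intramolecular Diels–Alder reaction that forms C8–C9 and C5–C10. The geranyl E-geometry fixes C9 relative to C10, and the endo transition state gives the trans ring fusion. The C9 aldehyde is then turned into a vinyl group, which is hydroborated and cross-coupled with a stereodefined enol triflate to give the Z side chain.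

Key step: step 7

Remark: the decalin is numbered as in labdanes (C1–C10; methyls on C4, C8, C10; side chain on C9). The (S)-oxazaborolidinium is assumed to lead to the (5R,9R,10S) series; if the sense of induction is the opposite, its mirror image is used.

Step 1
Reactants: 1 methyl geranate, methyl (2E)-3,7-dimethylocta-2,6-dienoate
Product: 2 methyl (2E)-7-chloro-3,7-dimethyloct-2-enoate
Conditions: dry HCl, CH2Cl2, −20 °C
Reagents that add atoms: hydrogen chloride, Cl
Why: Markovnikov hydrochlorination should occur only at the electron-rich trisubstituted 6,7-alkene, because the conjugated 2,3-alkene is deactivated by the ester, so the (2E) geometry that later encodes C9/C10 is untouched.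

Step 2
Reactants: 3 (3E)-4-methoxypent-3-en-2-one
Product: 4 (3E)-4-methoxy-2-(trimethylsilyloxy)penta-1,3-diene
Conditions: Me3SiCl, Et3N, ZnCl2 (cat.), Et2O, rt to 40 °C
Reagents that add atoms: chlorotrimethylsilane, C[Si](C)(C)Cl
Why: Soft enolisation and O-silylation of the vinylogous ester at its acetyl methyl (Danishefsky-type diene synthesis) should give the cross-conjugated silyloxydiene that carries C5–C8 and the 8-methyl group.

Step 3
Reactants: 2 methyl (2E)-7-chloro-3,7-dimethyloct-2-enoate; 4 (3E)-4-methoxy-2-(trimethylsilyloxy)penta-1,3-diene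
Product: 5 methyl (2E,10E)-11-methoxy-3,7,7-trimethyl-9-oxododeca-2,10-dienoate
Conditions: TiCl4, CH2Cl2, −78 to −45 °C
Reagents that add atoms: none
Why: In this Reetz-type SN1 α-tert-alkylation (Mukaiyama alkylation), TiCl4 ionises the tertiary chloride and the terminal CH2 of diene 4 should trap the cation, creating the quaternary C4 and the C4–C5 bond and returning the vinylogous ester, while the conjugated ester is inert.

Step 4
Reactants: 5 methyl (2E,10E)-11-methoxy-3,7,7-trimethyl-9-oxododeca-2,10-dienoate
Product: 6 methyl (2E,8Z,10E)-11-methoxy-3,7,7-trimethyl-9-(triisopropylsilyloxy)dodeca-2,8,10-trienoate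
Conditions: i-Pr3SiOTf, Et3N, Et2O, 0 °C to rt
Reagents that add atoms: triisopropylsilyl triflate, CC(C)[Si](OS(=O)(=O)C(F)(F)F)(C(C)C)C(C)C
Why: Silyl triflate/amine soft enolisation of the vinylogous ester toward its only α′ methylene (C5) should give the (Z)-silyl enol ether, a 1-methoxy-3-silyloxydiene with the tether in the outside position, by analogy with the preparation of 4; Et3N does not enolise the methyl ester.

Step 5
Reactants: 6 methyl (2E,8Z,10E)-11-methoxy-3,7,7-trimethyl-9-(triisopropylsilyloxy)dodeca-2,8,10-trienoate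
Product: 7 (2E,8Z,10E)-11-methoxy-3,7,7-trimethyl-9-(triisopropylsilyloxy)dodeca-2,8,10-trien-1-ol
Conditions: i-Bu2AlH, CH2Cl2, −78 °C; aqueous potassium sodium tartrate work-up
Reagents that add atoms: none
Why: i-Bu2AlH should reduce the conjugated ester 1,2 to the allylic alcohol, the ketone being masked as the bis-enol ether.

Step 6
Reactants: 7 (2E,8Z,10E)-11-methoxy-3,7,7-trimethyl-9-(triisopropylsilyloxy)dodeca-2,8,10-trien-1-ol
Product: 8 (2E,8Z,10E)-11-methoxy-3,7,7-trimethyl-9-(triisopropylsilyloxy)dodeca-2,8,10-trienal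
Conditions: MnO2, CH2Cl2, 0 °C to rt; used at once
Reagents that add atoms: none
Why: MnO2 should oxidise the allylic alcohol selectively to the (2E)-enal under neutral conditions that leave the acid-sensitive diene and the alkene geometry intact.

Step 7
Reactants: 8 (2E,8Z,10E)-11-methoxy-3,7,7-trimethyl-9-(triisopropylsilyloxy)dodeca-2,8,10-trienal
Product: 9 (5R,8R,9S,10R)-8-methoxy-4,4,8,10-tetramethyl-6-(triisopropylsilyloxy)-trans-decal-6-ene-9-carbaldehyde (labdane numbering)
Conditions: (S)-B-(o-tolyl) diphenylprolinol oxazaborolidine (20 mol %), Tf2NH (18 mol %), CH2Cl2, −78 to −40 °C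
Reagents that add atoms: none
Why: The triflimide-activated oxazaborolidinium binds the formyl group of 8, and the electron-rich 1-methoxy-3-silyloxydiene adds across the (2E)-enal in an asynchronous (Michael-first) endo [4+2] cycloaddition that forms C5–C10 and then C8–C9. The closest known reaction types are the catalytic enantioselective type 1 intramolecular Diels–Alder reaction of 2,8,10-trienals and the Danishefsky-diene route to cyclohexenones. Ring B closes as the new cyclohexene and ring A as the four-carbon tether ring (in the stepwise limit, 6-exo attack of C5 on C10, then 6-exo closure of the C9 enolate onto the C8 oxocarbenium). C9 relative to C10 follows from suprafacial addition to the E alkene (CHO cis to the C10 methyl); C5 follows from the endo transition state with a chair tether (H-5 anti to the C10 methyl, trans-decalin); the transient C8 centre follows from the diene geometry; the absolute configuration comes from the catalyst shielding one enal face. The step needs carbo- over hetero-cycloaddition and endo over exo closure: attack of the diene on C=O would require an eight-membered ring, and the outside tether on the (Z)-silyl enol ether, the gem-dimethyl group next to the diene and the Lewis acid favour the endo chair arrangement. The bulky triisopropylsilyl group should suppress silyl transfer, which would otherwise open an achiral background pathway.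

Step 8
Reactants: 9 (5R,8R,9S,10R)-8-methoxy-4,4,8,10-tetramethyl-6-(triisopropylsilyloxy)-trans-decal-6-ene-9-carbaldehyde
Product: 11 (5R,9R,10S)-4,4,8,10-tetramethyl-9-vinyl-trans-decal-7-en-6-one, via masked vinyl cycloadduct 10 (not isolated)
Conditions: Ph3PCH3Br, KN(SiMe3)2, THF, −78 to 0 °C; then aq. HF, MeCN, 0 °C
Reagents that add atoms: methyltriphenylphosphonium bromide, C[P+](c1ccccc1)(c1ccccc1)c1ccccc1.[Br-]
Why: Wittig methylenation of the hindered aldehyde (its equatorial C9 configuration is also the thermodynamic one), then Danishefsky-type unmasking with HF (desilylation followed by E1cB loss of methanol), should give the C7=C8 enone and erase the auxiliary C8 centre without touching C5, C9 or C10.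

Step 9
Reactants: 12 tert-butyl 4-chloro-3-oxobutanoate
Product: 13 tert-butyl 4-acetoxy-3-oxobutanoate
Conditions: CH3CO2K, DMF, rt
Reagents that add atoms: potassium acetate, CC(=O)[O-].[K+]
Why: SN2 displacement of the activated primary α′-chloride by acetate should proceed cleanly.

Step 10
Reactants: 13 tert-butyl 4-acetoxy-3-oxobutanoate
Product: 14 tert-butyl (2E)-4-acetoxy-3-(trifluoromethylsulfonyloxy)but-2-enoate
Conditions: aq. Me4NOH, Tf2O, toluene, 0–5 °C, short contact time
Reagents that add atoms: triflic anhydride, O=S(=O)(OS(=O)(=O)C(F)(F)F)C(F)(F)F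
Why: In this Frantz-type enol triflation the non-chelated tetramethylammonium enolate should give the (E)-enol triflate, which places CH2OAc cis to the ester as required for the 13Z alkene.

Step 11
Reactants: 11 (5R,9R,10S)-4,4,8,10-tetramethyl-9-vinyl-trans-decal-7-en-6-one; 14 tert-butyl (2E)-4-acetoxy-3-(trifluoromethylsulfonyloxy)but-2-enoate
Product: 16 tert-butyl (5R,9R,10S,13Z)-16-acetoxy-6-oxo-ent-labda-7,13-dien-15-oate, via B-alkyl-9-BBN adduct 15 (not isolated)
Conditions: 9-BBN, THF, 0 °C to rt; then 14, PdCl2(dppf) (5 mol %), AsPh3, aq. K3PO4, DMF, rt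
Reagents that add atoms: none
Why: Anti-Markovnikov hydroboration of the only monosubstituted alkene with 9-BBN, followed by B-alkyl Suzuki–Miyaura coupling (retention at the enol triflate carbon), should form C12–C13 and deliver the 13Z side chain.

Step 12
Reactants: 16 tert-butyl (5R,9R,10S,13Z)-16-acetoxy-6-oxo-ent-labda-7,13-dien-15-oate
Product: 17 CNP0145331.2, (5R,9R,10S,13Z)-16-acetoxy-6-oxo-ent-labda-7,13-dien-15-oic acid
Conditions: CF3CO2H, CH2Cl2, 0 °C
Reagents that add atoms: none
Why: Acidolysis of the tert-butyl ester (loss of isobutene) should free the acid, while the primary acetate and the enone are stable to cold TFA.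

Compound list
1 | methyl geranate, methyl (2E)-3,7-dimethylocta-2,6-dienoate | COC(=O)/C=C(\C)CCC=C(C)C | starting material
2 | methyl (2E)-7-chloro-3,7-dimethyloct-2-enoate | COC(=O)/C=C(\C)CCCC(C)(C)Cl | intermediate
3 | (3E)-4-methoxypent-3-en-2-one | CC(=O)/C=C(\C)OC | starting material
4 | (3E)-4-methoxy-2-(trimethylsilyloxy)penta-1,3-diene | C=C(O[Si](C)(C)C)/C=C(\C)OC | intermediate
5 | methyl (2E,10E)-11-methoxy-3,7,7-trimethyl-9-oxododeca-2,10-dienoate | COC(=O)/C=C(\C)CCCC(C)(C)CC(=O)/C=C(\C)OC | intermediate
6 | methyl (2E,8Z,10E)-11-methoxy-3,7,7-trimethyl-9-(triisopropylsilyloxy)dodeca-2,8,10-trienoate | COC(=O)/C=C(\C)CCCC(C)(C)/C=C(O[Si](C(C)C)(C(C)C)C(C)C)/C=C(\C)OC | intermediate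
7 | (2E,8Z,10E)-11-methoxy-3,7,7-trimethyl-9-(triisopropylsilyloxy)dodeca-2,8,10-trien-1-ol | OC/C=C(\C)CCCC(C)(C)/C=C(O[Si](C(C)C)(C(C)C)C(C)C)/C=C(\C)OC | intermediate
8 | (2E,8Z,10E)-11-methoxy-3,7,7-trimethyl-9-(triisopropylsilyloxy)dodeca-2,8,10-trienal | O=C/C=C(\C)CCCC(C)(C)/C=C(O[Si](C(C)C)(C(C)C)C(C)C)/C=C(\C)OC | intermediate
9 | cycloadduct, (5R,8R,9S,10R)-8-methoxy-4,4,8,10-tetramethyl-6-(triisopropylsilyloxy)-trans-decal-6-ene-9-carbaldehyde (labdane numbering; 9-CHO cis to 10-Me and 8-OMe, H-5 anti to 10-Me) | O=C[C@@H]1[C@](C)(OC)C=C(O[Si](C(C)C)(C(C)C)C(C)C)[C@@H]2C(C)(C)CCC[C@@]12C | intermediate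
10 | masked vinyl cycloadduct, (5R,8S,9S,10S)-8-methoxy-4,4,8,10-tetramethyl-6-(triisopropylsilyloxy)-9-vinyl-trans-decal-6-ene | C=C[C@@H]1[C@](C)(OC)C=C(O[Si](C(C)C)(C(C)C)C(C)C)[C@@H]2C(C)(C)CCC[C@@]12C | intermediate
11 | vinyl enone, (5R,9R,10S)-4,4,8,10-tetramethyl-9-vinyl-trans-decal-7-en-6-one | C=C[C@@H]1C(C)=CC(=O)[C@@H]2C(C)(C)CCC[C@@]12C | intermediate
12 | tert-butyl 4-chloro-3-oxobutanoate | ClCC(=O)CC(=O)OC(C)(C)C | starting material
13 | tert-butyl 4-acetoxy-3-oxobutanoate | CC(=O)OCC(=O)CC(=O)OC(C)(C)C | intermediate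
14 | tert-butyl (2E)-4-acetoxy-3-(trifluoromethylsulfonyloxy)but-2-enoate | CC(=O)OC/C(OS(=O)(=O)C(F)(F)F)=C\C(=O)OC(C)(C)C | intermediate
15 | B-alkyl-9-BBN adduct of 11 (boron on C12) | B1(CC[C@@H]3C(C)=CC(=O)[C@@H]4C(C)(C)CCC[C@@]34C)C2CCCC1CCC2 | intermediate
16 | tert-butyl (5R,9R,10S,13Z)-16-acetoxy-6-oxo-ent-labda-7,13-dien-15-oate | CC(=O)OC/C(=C\C(=O)OC(C)(C)C)CC[C@@H]1C(C)=CC(=O)[C@@H]2C(C)(C)CCC[C@@]12C | intermediate
17 | CNP0145331.2, (5R,9R,10S,13Z)-16-acetoxy-6-oxo-ent-labda-7,13-dien-15-oic acid | CC(=O)OC/C(=C\C(=O)O)CC[C@@H]1C(C)=CC(=O)[C@@H]2C(C)(C)CCC[C@@]12C | target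

Total step count: 12. Longest linear sequence: 9 steps (steps 1, 3, 4, 5, 6, 7, 8, 11, 12).

Steps most likely to fail

Step 7. The catalyst may discriminate poorly between the faces of the β,β-disubstituted enal, an uncatalysed or silyl-transfer background cycloaddition may erode the enantiomeric purity, exo closure may give cis ring fusion, and the congested C5–C10 bond may form slowly. The fallback sets out from 5 and returns at 11, replacing catalyst control by auxiliary control on the diene (Rawal-type). The methoxy group of 5 is exchanged for trans-2,5-diphenylpyrrolidine (the enantiomer that furnishes 11; MeOH, rt) to give the vinylogous amide ester F1. i-Bu2AlH reduces the ester to the allylic alcohol F2 and MnO2 gives the enal F3. t-BuMe2SiOTf/Et3N converts the vinylogous amide into the 1-amino-3-silyloxydiene F4, which should undergo an uncatalysed, auxiliary-controlled endo intramolecular Diels–Alder reaction on warming to give the cycloadduct F5. Wittig methylenation gives the vinyl cycloadduct F6, and aqueous HF releases the auxiliary and the silyl group to give 11. The auxiliary's sense of induction is to be established on the first run.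

Step 3. The tertiary cation may lose a proton instead of being captured, TiCl4 may decompose the acid-sensitive diene 4, and the product may be alkylated or attacked a second time. The fallback sets out from 2 and returns at 5. Chloride 2 is alkylated under the same Reetz conditions with the robust acetone enol ether 2-(trimethylsilyloxy)propene to give the methyl ketone F7. Me3SiOTf/Et3N gives the terminal silyl enol ether F8, whose Mukaiyama addition to trimethyl orthoacetate (Me3SiOTf cat.) gives the β-keto ketal F9. Loss of methanol on acidic silica gives 5.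

Step 11. 9-BBN may reduce the enone 1,2 in competition with hydroboration, the alkylborane may undergo protodeboronation or β-hydride elimination during coupling, and zerovalent palladium may ionise the allylic acetate. The fallback sets out from 9 and returns at 17, coupling before the ketone is unmasked. Wittig methylenation of 9 with a buffered, non-acidic work-up gives 10 as an isolated compound. With no carbonyl present, 9-BBN should give the borane F10 cleanly, and coupling with 14 gives the masked ester F11. Wet CF3CO2H then removes the silyl group, eliminates methanol and cleaves the tert-butyl ester in one operation to give 17.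

Further compounds
F1 | step 7 | methyl (2E,10E)-11-(trans-2,5-diphenylpyrrolidin-1-yl)-3,7,7-trimethyl-9-oxododeca-2,10-dienoate (structures F1–F6 do not show the hand of the auxiliary) | COC(=O)/C=C(\C)CCCC(C)(C)CC(=O)/C=C(\C)N1C(c2ccccc2)CCC1c1ccccc1
F2 | step 7 | (2E,10E)-11-(trans-2,5-diphenylpyrrolidin-1-yl)-1-hydroxy-3,7,7-trimethyldodeca-2,10-dien-9-one | OC/C=C(\C)CCCC(C)(C)CC(=O)/C=C(\C)N1C(c2ccccc2)CCC1c1ccccc1
F3 | step 7 | (2E,10E)-11-(trans-2,5-diphenylpyrrolidin-1-yl)-3,7,7-trimethyl-9-oxododeca-2,10-dienal | O=C/C=C(\C)CCCC(C)(C)CC(=O)/C=C(\C)N1C(c2ccccc2)CCC1c1ccccc1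
F4 | step 7 | (2E,8Z,10E)-9-(tert-butyldimethylsilyloxy)-11-(trans-2,5-diphenylpyrrolidin-1-yl)-3,7,7-trimethyldodeca-2,8,10-trienal | O=C/C=C(\C)CCCC(C)(C)/C=C(O[Si](C)(C)C(C)(C)C)/C=C(\C)N1C(c2ccccc2)CCC1c1ccccc1
F5 | step 7 | amino cycloadduct, 6-(tert-butyldimethylsilyloxy)-8-(trans-2,5-diphenylpyrrolidin-1-yl)-4,4,8,10-tetramethyl-trans-decal-6-ene-9-carbaldehyde (ring stereochemistry as in 9) | O=C[C@@H]1[C@](C)(N2C(c3ccccc3)CCC2c2ccccc2)C=C(O[Si](C)(C)C(C)(C)C)[C@@H]4C(C)(C)CCC[C@@]14C
F6 | step 7 | 9-vinyl analogue of F5 | C=C[C@@H]1[C@](C)(N2C(c3ccccc3)CCC2c2ccccc2)C=C(O[Si](C)(C)C(C)(C)C)[C@@H]4C(C)(C)CCC[C@@]14C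
F7 | step 3 | methyl (2E)-3,7,7-trimethyl-9-oxodec-2-enoate | COC(=O)/C=C(\C)CCCC(C)(C)CC(C)=O
F8 | step 3 | methyl (2E)-3,7,7-trimethyl-9-(trimethylsilyloxy)deca-2,9-dienoate | COC(=O)/C=C(\C)CCCC(C)(C)CC(=C)O[Si](C)(C)C
F9 | step 3 | methyl (2E)-11,11-dimethoxy-3,7,7-trimethyl-9-oxododec-2-enoate | COC(=O)/C=C(\C)CCCC(C)(C)CC(=O)CC(C)(OC)OC
F10 | step 11 | B-alkyl-9-BBN adduct of 10 (boron on C12) | B1(CC[C@@H]3[C@](C)(OC)C=C(O[Si](C(C)C)(C(C)C)C(C)C)[C@@H]4C(C)(C)CCC[C@@]34C)C2CCCC1CCC2
F11 | step 11 | masked coupled ester, tert-butyl (13Z)-16-acetoxy-8-methoxy-6-(triisopropylsilyloxy)-ent-labda-6,13-dien-15-oate (ring stereochemistry as in 10) | CC(=O)OC/C(=C\C(=O)OC(C)(C)C)CC[C@@H]1[C@](C)(OC)C=C(O[Si](C(C)C)(C(C)C)C(C)C)[C@@H]2C(C)(C)CCC[C@@]12C
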